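All runs are calculated with constants of no real substance; noise was put on by code.

Tuesday's run hints at how many chains began: from 2.00 min on, monomer in chains and free monomer together fall short of the charge by 5.00% on average, a reading with 1.5 percentage points of scatter on each figure.

| setting | Monday's | Tuesday's | flask |
|---|---|---|---|
| free monomer | 0.11 M | 0.11 M | 0.11 M |
| transfer agent | 1.1 mM | 1.1 mM | 1.10 mM |
| initiator | 7.4 mM | 16 mM | 11 mM |
| remark | run made earlier | run made earlier |  |
| time |  |  | 5.0 min |

- Monday's (time / min: monomer in chains / %, free monomer / %): 0.417: 11, 88; 1.33: 33, 70; 2.00: 40, 59; 3.00: 53, 45; 5.00: 68, 26; 6.00: 75, 22
- Tuesday's (time / min: monomer in chains / %, free monomer / %): 1.00: 45, 54; 2.00: 65, 29; 3.00: 79, 16; 4.00: 89, 7; 5.00: 91, 6; 6.00: 92, 1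

(standard deviation of a reading: 1.5 percentage points)

- the average divides the monomer in chains by the number of chains begun, living and dead together
- the analysis behind the earlier runs scatters by 1.5 percentage points, standard deviation
- the earlier runs do not show the number of chains; that part of a forecast is a guess

- whether the average number of monomer units in a chain (chains begun, living or dead) reaches 10 by 5.0 min (no / yes)
- average number of monomer units in a chain (chains begun, living or dead) at 5.0 min

Turn the question round: what must be true for your flask to reach 10? In Monday's run free monomer falls close to a plain exponential (pseudo-first-order), and its reading at 5.00 min gives a rate constant of 0.269 /min. Tuesday's run, with 2.16 times the initiator, reads 2.30 times that rate, so scale by charge: the flask gets 0.400 /min. By this estimate 86.5% of the flask's free monomer has reacted by 5.0 min, and you count all of that as monomer in chains. Divide that amount by 10 and you have the chain allowance, the most chains that may begin if the average is to reach the length wanted: 9.51 mM.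

So, if the whole charge of initiator reacts and each initiator begins at most one chain, at least 13.5% of the flask's initiator must fail to begin a chain. If each monomer unit missing on Tuesday took one initiator with it, Tuesday lost 34.4% of its initiator, more than that. At this share my reckoning gives 7.22 mM of chains begun in the flask, fewer than the allowance, and so an average of 13.2 at 5.0 min: my answer is yes.

The forecast differs. It says no, with an average of 8, from about 12 mM of chains, reading the runs as “each initiator starting one chain”.

The flask gives yes: the average passes 10 at 3.02 min and stands at 12.2 at 5.0 min.

    free monomer + initiator → living end + monomer in chains (k = 0.504 /M/s)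
    free monomer + living end → monomer in chains + living end, rate k2*[living end]*[free monomer] (k = 1.02 /M/s)
    living end + transfer agent → dead chain (kL = 3.07 /M/s)
    free monomer + initiator → spent initiator (k = 0.232 /M/s)

With the flask's own 83.8% of monomer in chains at 5.00 min, the allowance is 9.22 mM, and chains begun, living ends plus dead chains, stand at 7.53 mM, less than the allowance. At 1.53 min the flask's initiator has a half-life of 0.40 min by the step that begins chains against 0.88 min by the step to spent initiator, a selectivity factor of about twice, and at 5.00 min spent initiator stands at 3.47 mM.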